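**Retrosynthetic overview**

Flavan numbering is used (O1, C2–C4, C4a, C5–C8, C8a). Ring A is the benzo ring, ring B the 2-aryl group, ring C the pyran, and rings D and E the resorcinol and catechol rings of the stilbene. The C4–ring D bond is cut last: piceatannol attacks the flavan-4-yl cation of a 2,3-trans-3,4-cis flavan-3,4-diol anti to O3.
The diol comes from OsO4 addition to a (2S)-flav-3-ene on the face opposite ring B, so only C2 has to be made by asymmetric catalysis.
Ring C is the only ring that is built. It is closed at O1–C8a in a tandem aryne annulation of a Z-configured C4,O1-dilithio allyl alkoxide with a 2-chloro-6-fluoroaryllithium, which acts as a "benzdiyne" over C4a, C8a and C8. C4–C4a forms first and O1–C8a closes the ring.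
Enabling feature: ring A carries carbon (C4 on C4a) and oxygen (O1 on C8a) on neighbouring atoms, followed by an unsubstituted C8 and the oxygen-bearing C7. A halogen parked on C8 steers the first aryne and then leaves, and O7 steers the second.
Fragments: 4-(methoxymethoxy)benzaldehyde and trimethylsilylacetylene (ring B, C2–C4), 4-chloro-2-fluorophenol (ring A), piceatannol (rings D and E).

Key step: step 5

Assumption: (S,S)-ProPhenol is taken to direct the acetylide to the Si face of 3. Should the sense be the opposite, the (R,R) ligand is used and nothing else changes.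

Step 1
Reactants: 1 4-chloro-2-fluorophenol
Product: 2 4-chloro-2-fluoro-1-(methoxymethoxy)benzene
Conditions: NaH, MOMCl, THF, 0 °C to rt
Reagents that add atoms: chloromethyl methyl ether (MOMCl), COCCl
Why: Williamson ether synthesis on the phenol; the methoxymethyl acetal withstands alkyllithium reagents, leaves the C–H between fluorine and chlorine as the most acidic site and falls off under the acid of the last step.

Step 2
Reactants: 3 4-(methoxymethoxy)benzaldehyde; 4 trimethylsilylacetylene
Product: 6 (R)-1-[4-(methoxymethoxy)phenyl]-3-(trimethylsilyl)prop-2-yn-1-ol, via methylzinc acetylide 5 (not isolated)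
Conditions: Me2Zn (3 equiv), (S,S)-ProPhenol (10 mol %), Ph3PO (20 mol %), toluene, 0 °C
Reagents that add atoms: none
Why: Catalytic enantioselective alkynylation of an aryl aldehyde, in which zinc acetylide 5 is delivered inside the dinuclear zinc–ProPhenol complex to the Si face of 3, so the carbinol centre (the later C2) is set under ligand control.

Step 3
Reactants: 6 (R)-1-[4-(methoxymethoxy)phenyl]-3-(trimethylsilyl)prop-2-yn-1-ol
Product: 7 (R)-3-iodo-1-[4-(methoxymethoxy)phenyl]prop-2-yn-1-ol
Conditions: NIS, AgNO3 (10 mol %), DMF, rt, dark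
Reagents that add atoms: N-iodosuccinimide (NIS), O=C1CCC(=O)N1I
Why: Silver-catalysed iododesilylation of an alkynylsilane, an electrophilic ipso substitution at the sp carbon that does not touch the carbinol centre.

Step 4
Reactants: 7 (R)-3-iodo-1-[4-(methoxymethoxy)phenyl]prop-2-yn-1-ol
Product: 8 (S,Z)-3-iodo-1-[4-(methoxymethoxy)phenyl]prop-2-en-1-ol
Conditions: 2-nitrobenzenesulfonohydrazide, Et3N, THF/i-PrOH, rt
Reagents that add atoms: none
Why: Diimide reduction, in which concerted syn transfer of two hydrogens to the iodoalkyne gives the Z-iodoalkene with the C–I bond and the carbinol centre intact (the descriptor changes only because the priorities change).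

Step 5
Reactants: 8 (S,Z)-3-iodo-1-[4-(methoxymethoxy)phenyl]prop-2-en-1-ol; 2 4-chloro-2-fluoro-1-(methoxymethoxy)benzene
Product: 15 (S)-7-(methoxymethoxy)-2-[4-(methoxymethoxy)phenyl]-2H-chromene, via dilithio alkoxide 9 (not isolated), via aryllithium 10 (not isolated), via fluoroaryne 11 (not isolated), via fluoroaryllithium 12 (not isolated), via alkoxyaryne 13 (not isolated), via 8-lithiochromene 14 (not isolated)
Conditions: 8, MeLi (1.0 equiv) then t-BuLi (2.0 equiv), Et2O, −78 °C; 2, s-BuLi (1.0 equiv), THF, −78 °C; 10 added by cold cannula to 9 at −40 °C, then to rt; H2O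
Reagents that add atoms: none
Why: Proposed new method: on entering the warmer flask, aryllithium 10 loses LiCl before LiF (2-chloroaryllithiums collapse at far lower temperature than 2-fluoroaryllithiums) to give aryne 11 (C4a≡C8a), whose triple bond is distorted by the fluorine on C8 and in the same sense by the oxygen on C7, so that the vinyllithium carbon C4 of 9 adds at the remote C4a and the charge lands on C8a beside fluorine (12). Loss of LiF from 12 moves the triple bond one place to C8a≡C8 (13), now flanked by the acetal oxygen on C7, which directs a nucleophile to C8a (meta to oxygen, charge on C8 beside oxygen); the lithium alkoxide held there by the Z-alkene attacks this carbon in the plane of ring A and closes ring C in a 6-exo-dig mode by forming O1–C8a, and water protonates C8 of 14. The closest known reaction types are the tandem aryne sequence by which 2,6-dihaloaryl metals take up two aryl Grignard units (m-terphenyl synthesis), the domino 1,2-benzdiyne annulation of bis-nucleophiles and the classical intramolecular capture of an aryne by an alkoxide; new is a chiral C,O-dilithio reagent that places carbon and oxygen on neighbouring ring atoms. No stereocentre is created: C2 travels through as its lithium alkoxide, its C–O bond is never broken and the medium stays basic, so the acid-labile benzylic and allylic carbinol cannot ionise. The step needs carbon before oxygen (the vinyllithium is by far the better nucleophile of 9), capture of 11 by 9 and not by 10 (10 is flanked by two halogens and is kept at low stationary concentration by the slow addition) and ring closure before intermolecular attack on 13 (secured by the rigid Z-alkene tether).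

Step 6
Reactants: 15 (S)-7-(methoxymethoxy)-2-[4-(methoxymethoxy)phenyl]-2H-chromene
Product: 16 (2R,3S,4S)-7-(methoxymethoxy)-2-[4-(methoxymethoxy)phenyl]chromane-3,4-diol (2,3-trans-3,4-cis)
Conditions: OsO4 (3 mol %), NMO, acetone/H2O, 0 °C to rt
Reagents that add atoms: N-methylmorpholine N-oxide (NMO), C[N+]1([O-])CCOCC1; water, O
Why: Catalytic OsO4/NMO syn-dihydroxylation of a flav-3-ene, in which osmium adds to the face of C3=C4 opposite ring B on C2, so that substrate control sets C3 (S, trans to ring B) and C4 (S, cis to O3).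

Step 7
Reactants: 16 (2R,3S,4S)-7-(methoxymethoxy)-2-[4-(methoxymethoxy)phenyl]chromane-3,4-diol; 17 piceatannol
Product: 20 (2R,3S,4S)-4-{2-[(E)-2-(3,4-dihydroxyphenyl)ethenyl]-4,6-dihydroxyphenyl}-2-(4-hydroxyphenyl)chromane-3,7-diol, via flavan-4-yl cation 18 (not isolated), via bis-MOM ether 19 (not isolated)
Conditions: 17 (3 equiv), HCl (0.1 M in MeOH), argon, rt, then 45 °C
Reagents that add atoms: none
Why: Acid-catalysed Friedel–Crafts condensation of a flavan-3,4-diol with a phenolic nucleophile, in which ionisation of the C4 hydroxyl gives cation 18 (stabilised by O1 and O7), ring D of 17 attacks it through the carbon para to one hydroxyl and ortho to the other and from the face anti to O3 to set C4 (S, 3,4-trans, all substituents equatorial), and the same acid then cleaves the two methoxymethyl acetals of 19 by transacetalisation with methanol.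

**Compound list**

1 | 4-chloro-2-fluorophenol | Oc1ccc(Cl)cc1F | starting material
2 | 4-chloro-2-fluoro-1-(methoxymethoxy)benzene | COCOc1ccc(Cl)cc1F | intermediate
3 | 4-(methoxymethoxy)benzaldehyde | COCOc1ccc(C=O)cc1 | starting material
4 | trimethylsilylacetylene | C#C[Si](C)(C)C | starting material
5 | methyl[(trimethylsilyl)ethynyl]zinc | C[Zn]C#C[Si](C)(C)C | intermediate
6 | (R)-1-[4-(methoxymethoxy)phenyl]-3-(trimethylsilyl)prop-2-yn-1-ol | COCOc1ccc([C@@H](O)C#C[Si](C)(C)C)cc1 | intermediate
7 | (R)-3-iodo-1-[4-(methoxymethoxy)phenyl]prop-2-yn-1-ol | COCOc1ccc([C@@H](O)C#CI)cc1 | intermediate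
8 | (S,Z)-3-iodo-1-[4-(methoxymethoxy)phenyl]prop-2-en-1-ol | COCOc1ccc([C@@H](O)/C=C\I)cc1 | intermediate
9 | lithium (S,Z)-3-lithio-1-[4-(methoxymethoxy)phenyl]prop-2-en-1-olate | COCOc1ccc([C@@H](O[Li])/C=C\[Li])cc1 | intermediate
10 | 6-chloro-2-fluoro-3-(methoxymethoxy)phenyllithium | COCOc1ccc(Cl)c([Li])c1F | intermediate
11 | 3-fluoro-4-(methoxymethoxy)benzyne (C4a≡C8a) | COCOC1=C(F)C#CC=C1 | intermediate
12 | lithium (S,Z)-3-[3-fluoro-2-lithio-4-(methoxymethoxy)phenyl]-1-[4-(methoxymethoxy)phenyl]prop-2-en-1-olate | COCOc1ccc([C@@H](O[Li])/C=C\c2ccc(OCOC)c(F)c2[Li])cc1 | intermediate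
13 | lithium (S,Z)-3-[2,3-didehydro-4-(methoxymethoxy)phenyl]-1-[4-(methoxymethoxy)phenyl]prop-2-en-1-olate (aryne C8a≡C8) | COCOc1ccc([C@@H](O[Li])/C=C\C2=CC=C(OCOC)C#C2)cc1 | intermediate
14 | (S)-8-lithio-7-(methoxymethoxy)-2-[4-(methoxymethoxy)phenyl]-2H-chromene | COCOc1ccc([C@H]2Oc3c([Li])c(OCOC)ccc3C=C2)cc1 | intermediate
15 | (S)-7-(methoxymethoxy)-2-[4-(methoxymethoxy)phenyl]-2H-chromene | COCOc1ccc([C@H]2Oc3cc(OCOC)ccc3C=C2)cc1 | intermediate
16 | (2R,3S,4S)-7-(methoxymethoxy)-2-[4-(methoxymethoxy)phenyl]chromane-3,4-diol | COCOc1ccc([C@H]2Oc3cc(OCOC)ccc3[C@H](O)[C@@H]2O)cc1 | intermediate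
17 | piceatannol, (E)-4-[2-(3,5-dihydroxyphenyl)ethenyl]benzene-1,2-diol | Oc1cc(O)cc(/C=C/c2ccc(O)c(O)c2)c1 | starting material
18 | (2R,3S)-3-hydroxy-7-(methoxymethoxy)-2-[4-(methoxymethoxy)phenyl]chroman-4-ylium | COCOc1ccc([C@H]2Oc3cc(OCOC)ccc3[CH+][C@@H]2O)cc1 | intermediate
19 | 7,4'-bis(methoxymethyl) ether of 20 (2R,3S,4S) | COCOc1ccc([C@H]2Oc3cc(OCOC)ccc3[C@@H](c3c(O)cc(O)cc3/C=C/c3ccc(O)c(O)c3)[C@@H]2O)cc1 | intermediate
20 | (2R,3S,4S)-4-{2-[(E)-2-(3,4-dihydroxyphenyl)ethenyl]-4,6-dihydroxyphenyl}-2-(4-hydroxyphenyl)chromane-3,7-diol | Oc1ccc([C@H]2Oc3cc(O)ccc3[C@@H](c3c(O)cc(O)cc3/C=C/c3ccc(O)c(O)c3)[C@@H]2O)cc1 | target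

Total step count: 7. Longest linear sequence: 6 (steps 2 to 7).

**Steps most likely to fail**

1. Step 5.
- What may go wrong: aryne 11 may be captured by its own precursor 10 or by the alkoxide oxygen of 9. Fluoride may leave 10 before chloride. A proton transfer may quench 12 before fluoride leaves.
- The fallback sets out from 2 and 8 and comes back at 15. It makes the C4–C4a bond by cross-coupling.
- Miyaura borylation of the C–Cl bond of 2 (B2pin2, Pd(OAc)2, XPhos, KOAc, dioxane, 100 °C) should give the pinacol arylboronate F1.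
- Suzuki–Miyaura coupling of it with 8 (Pd(PPh3)4, K3PO4, THF/H2O, rt) keeps the alkene geometry and should give the Z-allylic alcohol F2, in which fluorine sits on C8.
- Lithium 2,2,6,6-tetramethylpiperidide (3 equiv, THF, −78 °C to rt) then takes the hydroxyl proton and the C8a proton beside fluorine, which leads to 12.
- From there the sequence 13, 14, 15 runs as in the main route, now as the classical intramolecular capture of a base-generated aryne by an alkoxide.

2. Step 7.
- What may go wrong: cation 18 may attack the ring D position between the two hydroxyls. Facial selectivity at C4 may be incomplete. The cation may self-condense with ring A of a second flavan unit. The methoxymethyl cation may alkylate the phenols.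
- The fallback sets out from 15 and 17 and comes back at 20. It replaces the ionising Friedel–Crafts event by a stereospecific epoxide opening with a site-defined aryl metal.
- 17 is protected (MOMCl, NaH, DMF, 0 °C) as the tetrakis(methoxymethyl) ether F3.
- NBS (CH2Cl2, −78 to 0 °C) brominates ring D para to one acetal oxygen and next to the styryl group to give the aryl bromide F4.
- n-BuLi (THF, −78 °C) turns it into the aryllithium F5.
- 15 is epoxidised with dimethyldioxirane (acetone/CH2Cl2, −20 °C) anti to ring B to give the 3,4-epoxyflavan F6.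
- This epoxide is opened by the aryllithium in the presence of BF3·OEt2 (THF, −78 °C) at benzylic C4 with inversion to give the hexakis(methoxymethyl) ether F7.
- HCl in MeOH (45 °C) then frees 20.

3. Step 2.
- What may go wrong: addition to the electron-rich aldehyde may be sluggish and the enantioselection insufficient.
- The fallback sets out from 3 and comes back at 7.
- Ethynylmagnesium bromide (THF, 0 °C) gives the racemic propargylic alcohol F8.
- Immobilised Candida antarctica lipase B with vinyl acetate (MTBE, 30 °C) is expected to acylate the enantiomer with aryl as the large and ethynyl as the medium group. This should give the (R)-acetate F9 and leave the (S)-alcohol F10.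
- NIS and AgNO3 (10 mol %, acetone, rt) convert that alcohol into 7 (same spatial arrangement, descriptor R through the change of priorities).

Further compounds
F1 | step 5 | 2-[3-fluoro-4-(methoxymethoxy)phenyl]-4,4,5,5-tetramethyl-1,3,2-dioxaborolane | COCOc1ccc(B2OC(C)(C)C(C)(C)O2)cc1F
F2 | step 5 | (S,Z)-3-[3-fluoro-4-(methoxymethoxy)phenyl]-1-[4-(methoxymethoxy)phenyl]prop-2-en-1-ol | COCOc1ccc([C@@H](O)/C=C\c2ccc(OCOC)c(F)c2)cc1
F3 | step 7 | (E)-3,3',4',5-tetrakis(methoxymethoxy)stilbene | COCOc1cc(OCOC)cc(/C=C/c2ccc(OCOC)c(OCOC)c2)c1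
F4 | step 7 | (E)-2-bromo-3,3',4',5-tetrakis(methoxymethoxy)stilbene | COCOc1cc(OCOC)c(Br)c(/C=C/c2ccc(OCOC)c(OCOC)c2)c1
F5 | step 7 | (E)-2-lithio-3,3',4',5-tetrakis(methoxymethoxy)stilbene | COCOc1cc(OCOC)c([Li])c(/C=C/c2ccc(OCOC)c(OCOC)c2)c1
F6 | step 7 | (2R,3S,4S)-3,4-epoxy-7-(methoxymethoxy)-2-[4-(methoxymethoxy)phenyl]chromane | COCOc1ccc([C@H]2Oc3cc(OCOC)ccc3[C@@H]4O[C@H]24)cc1
F7 | step 7 | hexakis(methoxymethyl) ether of 20 at the six phenolic oxygens (2R,3S,4S) | COCOc1ccc([C@H]2Oc3cc(OCOC)ccc3[C@@H](c3c(OCOC)cc(OCOC)cc3/C=C/c3ccc(OCOC)c(OCOC)c3)[C@@H]2O)cc1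
F8 | step 2 | rac-1-[4-(methoxymethoxy)phenyl]prop-2-yn-1-ol | COCOc1ccc(C(O)C#C)cc1
F9 | step 2 | (R)-1-[4-(methoxymethoxy)phenyl]prop-2-yn-1-yl acetate | COCOc1ccc([C@H](OC(C)=O)C#C)cc1
F10 | step 2 | (S)-1-[4-(methoxymethoxy)phenyl]prop-2-yn-1-ol | COCOc1ccc([C@@H](O)C#C)cc1
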